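Labdane numbering is used. Ring B (C5–C10) is read as a cyclohexene retron. The four-carbon unit C5–C6–C7–C8 is a diene and C9=C10 is the (E)-trisubstituted 6,7-alkene of a geranate chain, so the whole side chain is in place before any ring exists. One intramolecular Diels–Alder reaction of an acyclic trienal closes rings A and B together by forming the ring-fusion bond C5–C10 and the bond C8–C9. It sets C5, C9 and C10 under control of the C2 silyl ether and the C4 quaternary centre. The C17 formyl group activates the diene and is later converted into the exocyclic methylene by reductive alkene transposition.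

Key step: step 11

Remark on the chemistry: in step 5, (2R,5R)-2,5-diphenylpyrrolidine is assumed to deliver the (9S)-chloride; if the sense of induction is the opposite, its (2S,5S) enantiomer is used.

Step 1
Reactants: 1 6-methylhept-5-en-2-one; 2 tert-butyl diethylphosphonoacetate
Product: 3 tert-butyl (2E)-3,7-dimethylocta-2,6-dienoate (tert-butyl geranate)
Conditions: NaH, THF, 0 °C to rt; the minor 2Z isomer is removed by chromatography
Reagents that add atoms: none
Why: Horner–Wadsworth–Emmons olefination of a methyl ketone, in which reversible addition and the bulky tert-butyl ester should favour the E enoate that becomes C13=C14 of the target.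

Step 2
Reactants: 3 tert-butyl geranate
Product: 4 tert-butyl (2E)-5-(3,3-dimethyloxiran-2-yl)-3-methylpent-2-enoate (racemic)
Conditions: mCPBA, CH2Cl2, 0 °C
Reagents that add atoms: mCPBA O=C(OO)c1cccc(Cl)c1
Why: Prilezhaev epoxidation is chemoselective for the electron-rich trisubstituted alkene over the conjugated enoate, and the racemic centre is erased in step 4.

Step 3
Reactants: 4 epoxide
Product: 5 tert-butyl (2E)-6-hydroxy-3,7-dimethylocta-2,7-dienoate (racemic)
Conditions: Al(OiPr)3 (0.3 equiv), toluene, 110 °C
Reagents that add atoms: none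
Why: Lewis-acid-mediated epoxide-to-allylic-alcohol isomerisation, in which C–O cleavage at the tertiary carbon and syn loss of a methyl proton inside the aluminium alkoxide complex should give the secondary isopropenyl carbinol.

Step 4
Reactants: 5 allylic alcohol
Product: 7 tert-butyl (2E,6E)-3,7-dimethyl-10-oxodeca-2,6-dienoate, via allyl vinyl ether 6 (not isolated)
Conditions: ethyl vinyl ether (solvent), Hg(OAc)2 (5 mol%), 35 °C; evaporate; toluene, 120 °C, sealed tube
Reagents that add atoms: ethyl vinyl ether C=COCC
Why: Transvinylation followed by an aliphatic Claisen rearrangement through a chair transition state with the ester chain equatorial forms C1–C2 and sets the E geometry of C9=C10.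

Step 5
Reactants: 7 aldehyde
Product: 10 tert-butyl (2E,6E)-3,7-dimethyl-8-[(2R)-oxiran-2-yl]octa-2,6-dienoate, via α-chloro aldehyde 8 (not isolated), via chlorohydrin 9 (not isolated)
Conditions: NCS, (2R,5R)-2,5-diphenylpyrrolidine (10 mol%), CH2Cl2, 0 °C; then NaBH4, MeOH, 0 °C; then KOH, EtOH–H2O, rt
Reagents that add atoms: none
Why: Enamine-catalysed enantioselective α-chlorination sets C2 as the (S)-chloride, and reduction followed by intramolecular Williamson closure with inversion should give the (R)-epoxide with the C2–O configuration of the target.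

Step 6
Reactants: 10 epoxide; 11 tert-butyl methyl malonate
Product: 13 tert-butyl (3S,5R)-5-[(2E,6E)-8-tert-butoxy-2,6-dimethyl-8-oxoocta-2,6-dien-1-yl]-3-methyl-2-oxooxolane-3-carboxylate, via unmethylated lactone enolate 12 (not isolated)
Conditions: NaH, THF–DMPU (4:1), 65 °C; then MeI, 0 °C; the minor C4 epimer is removed by chromatography
Reagents that add atoms: iodomethane CI
Why: Malonate opening of the terminal epoxide at C3, lactonisation through the methyl ester only, and C-methylation of the planar enolate anti to the γ-side chain (1,3-induction) should set the C4 quaternary centre with methyl trans and CO2t-Bu cis to that chain.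

Step 7
Reactants: 13 lactone
Product: 14 tert-butyl (3S,5R)-5-[(2E,6E)-8-tert-butoxy-2,6-dimethyl-8-oxoocta-2,6-dien-1-yl]-2-hydroxy-3-methyloxolane-3-carboxylate (lactol as anomer mixture)
Conditions: i-Bu2AlH (1.1 equiv), CH2Cl2, −78 °C; aq. KNaC4H4O6 work-up
Reagents that add atoms: none
Why: Partial reduction of a lactone to the lactol, in which the stable tetrahedral aluminium alkoxide stops over-reduction and both tert-butyl esters should be too hindered to react at −78 °C.

Step 8
Reactants: 14 lactol
Product: 15 di-tert-butyl (2E,6E,9R,11S)-9-hydroxy-11-[(E)-2-iodoethenyl]-3,7,11-trimethyldodeca-2,6-dienedioate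
Conditions: CrCl2, CHI3, THF–dioxane, 0 °C to rt
Reagents that add atoms: iodoform IC(I)I
Why: Takai olefination under neutral conditions traps the open hydroxy aldehyde form, avoids base-induced deformylation of the α-formyl ester, and should give the E vinyl iodide from the hindered aldehyde.

Step 9
Reactants: 15 hydroxy vinyl iodide
Product: 16 di-tert-butyl (2E,6E,9R,11S)-9-(tert-butyldimethylsilyloxy)-11-[(E)-2-iodoethenyl]-3,7,11-trimethyldodeca-2,6-dienedioate
Conditions: TBSCl, imidazole, DMF, rt
Reagents that add atoms: TBSCl CC(C)(C)[Si](C)(C)Cl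
Why: Standard silylation gives an ether that blocks lactonisation onto the C19 ester and oxa-Michael addition later on, and that serves as the equatorial anchor in step 11.

Step 10
Reactants: 16 silyl ether
Product: 17 di-tert-butyl (2E,6E,9R,11S)-9-(tert-butyldimethylsilyloxy)-3,7,11-trimethyl-11-[(1E,3E)-5-oxopenta-1,3-dien-1-yl]dodeca-2,6-dienedioate
Conditions: acrolein, Pd(OAc)2 (5 mol%), n-Bu4NCl, NaHCO3, DMF, rt to 40 °C
Reagents that add atoms: acrolein C=CC=O
Why: Heck reaction under Jeffery conditions couples the vinyl iodide with retention and should give the (E,E)-dienal by syn insertion and syn β-hydride elimination.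

Step 11
Reactants: 17 trienal
Product: 19 di-tert-butyl 2α-(tert-butyldimethylsilyloxy)-17-oxolabda-7,13E-diene-15,19-dioate, via cycloadduct aldehyde 18 (not isolated)
Conditions: toluene (0.01 M), BHT (cat.), sealed tube, 165 °C; cool to rt; DBU (0.3 equiv)
Reagents that add atoms: none
Why: A thermal, concerted but asynchronous [4+2] cycloaddition (type 1 intramolecular Diels–Alder reaction of a 1,7,9-decatriene) between the formyl-activated C5=C6–C7=C8 diene and the unactivated (E)-C9=C10 alkene forms C5–C10 and C8–C9 at once, after which DBU moves the C6=C7 bond of the β,γ-unsaturated aldehyde 18 into conjugation and erases the C8 centre. Ring B closes as the six-membered cycloaddition ring, and ring A closes at the same moment as the fused six-membered ring spanned by the four-atom tether C4–C3–C2–C1 in a chair-like array. C9 relative to C10 follows from suprafacial addition to the E alkene, which keeps C20 and C11 cis (both β). C5 relative to C10 (trans fusion) follows from the transition state with the tether exo and C20 and C11 under the diene, because the cis alternative must place the fully substituted C9 instead of a methyl group in the axial site that faces the axial C19 ester. The absolute sense is relayed from C2 and C4, since only one chair has the OTBS group equatorial, whereas attack on the other face would stack OTBS, C18 and C20 in a 1,3,5-triaxial array. The step needs site selectivity for C9=C10 over the C13=C14 enoate, which the tether length secures, and the quaternary C4 (gem-disubstituent effect) and the formyl group must compensate for the missing dienophile activation.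

Step 12
Reactants: 19 conjugated enal
Product: 21 di-tert-butyl 2α-(tert-butyldimethylsilyloxy)labda-8(17),13E-diene-15,19-dioate, via tosylhydrazone 20 (not isolated)
Conditions: TsNHNH2, THF, rt; evaporate; catecholborane, CHCl3, −10 °C; then NaOAc·3H2O, 60 °C
Reagents that add atoms: none
Why: Hydrazone formation and Kabalka-type reduction give an allylic diazene whose retro-ene loss of N2 delivers hydrogen to C7 and moves the alkene to the exocyclic C8=C17 position, in analogy to myrtenal tosylhydrazone going to β-pinene.

Step 13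
Reactants: 21 protected diester
Product: 23 hypoxyterpoid A (2α-hydroxylabda-8(17),13E-diene-15,19-dioic acid), via bis(trimethylsilyl) ester 22 (not isolated)
Conditions: TMSOTf, 2,6-lutidine, CH2Cl2, 0 °C to rt; then HF·pyridine, pyridine, THF, 0 °C to rt
Reagents that add atoms: none
Why: Silyl-triflate cleavage of both tert-butyl esters in buffered medium and fluoride desilylation avoid strong protic acid, which would isomerise or cyclise the C8=C17 alkene, and the trans 1,3-relation of C2–OH and C19 excludes lactonisation.

Compound list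
1 | 6-methylhept-5-en-2-one | CC(C)=CCCC(C)=O | starting material
2 | tert-butyl diethylphosphonoacetate | CCOP(=O)(CC(=O)OC(C)(C)C)OCC | starting material
3 | tert-butyl (2E)-3,7-dimethylocta-2,6-dienoate | CC(C)=CCC/C(C)=C/C(=O)OC(C)(C)C | intermediate
4 | tert-butyl (2E)-5-(3,3-dimethyloxiran-2-yl)-3-methylpent-2-enoate, racemic | CC1(C)OC1CC/C(C)=C/C(=O)OC(C)(C)C | intermediate
5 | tert-butyl (2E)-6-hydroxy-3,7-dimethylocta-2,7-dienoate, racemic | C=C(C)C(O)CC/C(C)=C/C(=O)OC(C)(C)C | intermediate
6 | tert-butyl (2E)-6-(ethenyloxy)-3,7-dimethylocta-2,7-dienoate, racemic | C=COC(CC/C(C)=C/C(=O)OC(C)(C)C)C(C)=C | intermediate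
7 | tert-butyl (2E,6E)-3,7-dimethyl-10-oxodeca-2,6-dienoate | O=CCC/C(C)=C/CC/C(C)=C/C(=O)OC(C)(C)C | intermediate
8 | tert-butyl (2E,6E,9S)-9-chloro-3,7-dimethyl-10-oxodeca-2,6-dienoate | O=C[C@@H](Cl)C/C(C)=C/CC/C(C)=C/C(=O)OC(C)(C)C | intermediate
9 | tert-butyl (2E,6E,9S)-9-chloro-10-hydroxy-3,7-dimethyldeca-2,6-dienoate | OC[C@@H](Cl)C/C(C)=C/CC/C(C)=C/C(=O)OC(C)(C)C | intermediate
10 | tert-butyl (2E,6E)-3,7-dimethyl-8-[(2R)-oxiran-2-yl]octa-2,6-dienoate | C1O[C@@H]1C/C(C)=C/CC/C(C)=C/C(=O)OC(C)(C)C | intermediate
11 | tert-butyl methyl malonate | COC(=O)CC(=O)OC(C)(C)C | starting material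
12 | tert-butyl (5S)-5-[(2E,6E)-8-tert-butoxy-2,6-dimethyl-8-oxoocta-2,6-dien-1-yl]-2-oxooxolane-3-carboxylate (C3 epimers, present as sodium enolate; same spatial arrangement at the carbinol carbon as in 13) | O=C1O[C@H](C/C(C)=C/CC/C(C)=C/C(=O)OC(C)(C)C)CC1C(=O)OC(C)(C)C | intermediate
13 | tert-butyl (3S,5R)-5-[(2E,6E)-8-tert-butoxy-2,6-dimethyl-8-oxoocta-2,6-dien-1-yl]-3-methyl-2-oxooxolane-3-carboxylate (methyl trans to the side chain) | O=C1O[C@H](C/C(C)=C/CC/C(C)=C/C(=O)OC(C)(C)C)C[C@]1(C)C(=O)OC(C)(C)C | intermediate
14 | lactol of 13, (3S,5R), anomer mixture | OC1O[C@H](C/C(C)=C/CC/C(C)=C/C(=O)OC(C)(C)C)C[C@]1(C)C(=O)OC(C)(C)C | intermediate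
15 | di-tert-butyl (2E,6E,9R,11S)-9-hydroxy-11-[(E)-2-iodoethenyl]-3,7,11-trimethyldodeca-2,6-dienedioate | I/C=C/[C@@](C)(C(=O)OC(C)(C)C)C[C@H](O)C/C(C)=C/CC/C(C)=C/C(=O)OC(C)(C)C | intermediate
16 | TBS ether of 15 | I/C=C/[C@@](C)(C(=O)OC(C)(C)C)C[C@H](O[Si](C)(C)C(C)(C)C)C/C(C)=C/CC/C(C)=C/C(=O)OC(C)(C)C | intermediate
17 | di-tert-butyl (2E,6E,9R,11S)-9-(tert-butyldimethylsilyloxy)-3,7,11-trimethyl-11-[(1E,3E)-5-oxopenta-1,3-dien-1-yl]dodeca-2,6-dienedioate | O=C/C=C/C=C/[C@@](C)(C(=O)OC(C)(C)C)C[C@H](O[Si](C)(C)C(C)(C)C)C/C(C)=C/CC/C(C)=C/C(=O)OC(C)(C)C | intermediate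
18 | di-tert-butyl 2α-(tert-butyldimethylsilyloxy)-17-oxolabda-6,13E-diene-15,19-dioate (5α-H, 8α-H, 9α-H, 10β-methyl, 4β-ester) | O=C[C@H]1C=C[C@@H]2[C@](C)(C[C@@H](O[Si](C)(C)C(C)(C)C)C[C@]2(C)C(=O)OC(C)(C)C)[C@H]1CC/C(C)=C/C(=O)OC(C)(C)C | intermediate
19 | di-tert-butyl 2α-(tert-butyldimethylsilyloxy)-17-oxolabda-7,13E-diene-15,19-dioate | O=CC1=CC[C@@H]2[C@](C)(C[C@@H](O[Si](C)(C)C(C)(C)C)C[C@]2(C)C(=O)OC(C)(C)C)[C@H]1CC/C(C)=C/C(=O)OC(C)(C)C | intermediate
20 | (E)-N-tosylhydrazone of 19 | Cc1ccc(cc1)S(=O)(=O)N/N=C/C1=CC[C@@H]2[C@](C)(C[C@@H](O[Si](C)(C)C(C)(C)C)C[C@]2(C)C(=O)OC(C)(C)C)[C@H]1CC/C(C)=C/C(=O)OC(C)(C)C | intermediate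
21 | di-tert-butyl 2α-(tert-butyldimethylsilyloxy)labda-8(17),13E-diene-15,19-dioate | C=C1CC[C@@H]2[C@](C)(C[C@@H](O[Si](C)(C)C(C)(C)C)C[C@]2(C)C(=O)OC(C)(C)C)[C@H]1CC/C(C)=C/C(=O)OC(C)(C)C | intermediate
22 | bis(trimethylsilyl) 2α-(tert-butyldimethylsilyloxy)labda-8(17),13E-diene-15,19-dioate | C=C1CC[C@@H]2[C@](C)(C[C@@H](O[Si](C)(C)C(C)(C)C)C[C@]2(C)C(=O)O[Si](C)(C)C)[C@H]1CC/C(C)=C/C(=O)O[Si](C)(C)C | intermediate
23 | hypoxyterpoid A, (1S,3R,4aR,5S,8aR)-5-[(3E)-4-carboxy-3-methylbut-3-en-1-yl]-3-hydroxy-1,4a-dimethyl-6-methylidenedecahydronaphthalene-1-carboxylic acid | C=C1CC[C@@H]2[C@](C)(C[C@@H](O)C[C@]2(C)C(=O)O)[C@H]1CC/C(C)=C/C(=O)O | target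

Total step count: 13. Longest linear sequence: 13 steps (1 to 23).

Steps most likely to fail

Step 11 (key step).
- What may go wrong: The unactivated trisubstituted alkene may add too slowly. Thermal loss of isobutene from the esters or polymerisation of the dienal could then overtake the cycloaddition. The preference for the trans-fused transition state may also be insufficient.
- Fallback: It sets out from 17. The aldehyde is masked with HC(OMe)3 and PPTS in MeOH as the trienyl dimethyl acetal F1. Both rings are then closed with a cationic monovalent rhodium catalyst ([Rh(cod)Cl]2, AgSbF6, P[OCH(CF3)2]3, CH2Cl2, 40 °C). This metal-templated [4+2] reaction runs through oxidative cyclisation to a rhodacycle and reductive elimination instead of a pericyclic transition state. It needs no polarised partners and works near room temperature. It should give the cycloadduct acetal F2. Hydrolysis with oxalic acid in wet THF comes back to the route at 18, which DBU converts into 19.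

Step 6.
- What may go wrong: Facial selectivity in the methylation of the flat enolate may be poor, because the γ-side chain is remote, and the epoxide opening may be sluggish.
- Fallback: It sets out from 12, isolated by an acidic quench before MeI is added, and replaces substrate control by catalyst control. The method is phase-transfer methylation (MeI, solid Cs2CO3, toluene, −40 °C) with the matched enantiomer of a C2-symmetric binaphthyl-derived spiro ammonium bromide. This reaction type is established for α-tert-butoxycarbonyl lactones. It comes back at 13 and makes no new compound (F0).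

Step 8.
- What may go wrong: Slow ring opening of the lactol may let the chromium carbenoid decay before it meets the hindered aldehyde, and the E selectivity may erode.
- Fallback: It sets out from 13. The lactone is opened with MeNH(OMe)·HCl and i-PrMgCl (THF, −20 °C) to the hydroxy Weinreb amide F3. Silylation (TBSCl, imidazole, DMF) gives the silylated Weinreb amide F4. Reduction with i-Bu2AlH (CH2Cl2, −78 °C) gives the open-chain aldehyde F5, which cannot close to a lactol. The Takai olefination (CrCl2, CHI3) is run on this aldehyde, and the fallback comes back at 16.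

Further compounds
F1 | step 11 | dimethyl acetal of trienal 17 | COC(OC)/C=C/C=C/[C@@](C)(C(=O)OC(C)(C)C)C[C@H](O[Si](C)(C)C(C)(C)C)C/C(C)=C/CC/C(C)=C/C(=O)OC(C)(C)C
F2 | step 11 | dimethyl acetal of cycloadduct 18 | COC(OC)[C@H]1C=C[C@@H]2[C@](C)(C[C@@H](O[Si](C)(C)C(C)(C)C)C[C@]2(C)C(=O)OC(C)(C)C)[C@H]1CC/C(C)=C/C(=O)OC(C)(C)C
F0 | step 6 | none | none
F3 | step 8 | hydroxy Weinreb amide from lactone 13 | CON(C)C(=O)[C@@](C)(C(=O)OC(C)(C)C)C[C@H](O)C/C(C)=C/CC/C(C)=C/C(=O)OC(C)(C)C
F4 | step 8 | TBS ether of F3 | CON(C)C(=O)[C@@](C)(C(=O)OC(C)(C)C)C[C@H](O[Si](C)(C)C(C)(C)C)C/C(C)=C/CC/C(C)=C/C(=O)OC(C)(C)C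
F5 | step 8 | open-chain silyloxy aldehyde | O=C[C@@](C)(C(=O)OC(C)(C)C)C[C@H](O[Si](C)(C)C(C)(C)C)C/C(C)=C/CC/C(C)=C/C(=O)OC(C)(C)C
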